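## Retrosynthetic overview

1. Feature: in the carbocycle C4a-C5-C6-C7-C8-C8a of the 6H-isochromene-6,8-dione, C7 (O, CH3) is a tertiary carbinol carbon directly bonded to the C8 ketone. This alpha-ketol is the retron of a crossed benzoin between a C8 aldehyde on the pyran ring and a C7 methyl ketone.
2. Disconnections: the C7-O linoleate ester (last); C7-C8 by an enantioselective carbene-catalysed aldehyde-ketone benzoin; C4a=C5 by sulfide contraction of a pyran-4-thione with 1-bromobutane-2,3-dione; C8a-C8 by Pd formylation of allomaltol triflate.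
3. C4a=C5 is made through a sulfur tether. A 4-alkoxypyrylium salt with a free C1-H should take a soft enol nucleophile next to the ring oxygen, whereas the tether delivers the carbon to C4a only.
4. Ring order: the pyran ring (O2, C1, C3, C4, C4a, C8a) comes with kojic acid. The carbocycle is closed second, in the step that also sets C7.

Key step: step 10

Assumption: the sense of induction of the aminoindanol triazolium salt on this substrate cannot be predicted with certainty. The (5aR,10bS) salt is written; if it delivers C8 to the Re face of the C7 ketone, its equally available (5aS,10bR) antipode is used with nothing else changed.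

## Route

Step 1
Reactants: 1 kojic acid (5-hydroxy-2-(hydroxymethyl)-4H-pyran-4-one)
Product: 2 chlorokojic acid (2-(chloromethyl)-5-hydroxy-4H-pyran-4-one)
Conditions: SOCl2 (neat), rt
Reagents that add atoms: thionyl chloride, O=S(Cl)Cl
Why: Chlorodehydroxylation through the chlorosulfite takes only the primary allylic-type alcohol, because the enolic 5-OH on the sp2 carbon cannot be substituted.

Step 2
Reactants: 2 chlorokojic acid
Product: 3 allomaltol (5-hydroxy-2-methyl-4H-pyran-4-one)
Conditions: Zn dust, conc. HCl, H2O, 70 °C
Reagents that add atoms: none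
Why: Dissolving-metal reductive dehalogenation cleaves the activated C-Cl bond (a vinylogous alpha-halo ketone) and leaves the pyranone ring untouched.

Step 3
Reactants: 3 allomaltol
Product: 4 6-methyl-4-oxo-4H-pyran-3-yl trifluoromethanesulfonate
Conditions: Tf2O, pyridine, CH2Cl2, 0 °C
Reagents that add atoms: triflic anhydride, O=S(=O)(OS(=O)(=O)C(F)(F)F)C(F)(F)F
Why: O-sulfonylation of the acidic enol is fast, and it is the only OH group in the molecule.

Step 4
Reactants: 4 6-methyl-4-oxo-4H-pyran-3-yl trifluoromethanesulfonate
Product: 5 6-methyl-4-oxo-4H-pyran-3-carbaldehyde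
Conditions: CO (1 atm), Et3SiH, Pd(OAc)2 (cat.), dppp (cat.), Et3N, DMF, 70 °C
Reagents that add atoms: carbon monoxide, [C-]#[O+]
Why: In this palladium-catalysed reductive carbonylation (formylation) of an enol triflate, oxidative addition into the C-OTf bond of the electron-poor pyranone, CO insertion and hydride transfer from the silane to the acylpalladium species should give the aldehyde.

Step 5
Reactants: 5 6-methyl-4-oxo-4H-pyran-3-carbaldehyde
Product: 6 5-(1,3-dioxolan-2-yl)-2-methyl-4H-pyran-4-one
Conditions: HOCH2CH2OH, p-TsOH (cat.), toluene, reflux (Dean-Stark)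
Reagents that add atoms: ethylene glycol, OCCO
Why: Acid-catalysed acetalisation driven by azeotropic removal of water masks the formyl group, which would otherwise be thionated in step 6, while the vinylogous ester carbonyl does not ketalise.

Step 6
Reactants: 6 5-(1,3-dioxolan-2-yl)-2-methyl-4H-pyran-4-one
Product: 7 5-(1,3-dioxolan-2-yl)-2-methyl-4H-pyran-4-thione
Conditions: Lawesson's reagent (0.55 equiv), toluene, 80 °C
Reagents that add atoms: Lawesson's reagent, COc1ccc(cc1)P1(=S)SP(=S)(S1)c1ccc(OC)cc1
Why: Thionation with Lawesson's reagent (thiaoxaphosphetane formation and cycloreversion) is standard for 4-pyranones, whose polarised carbonyl oxygen is strongly nucleophilic, and the dioxolane offers the reagent no C=O.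

Step 7
Reactants: 8 butane-2,3-dione
Product: 9 1-bromobutane-2,3-dione
Conditions: Br2 (0.9 equiv, slow addition), CHCl3, 50 °C; distillation
Reagents that add atoms: bromine, BrBr
Why: Acid-catalysed alpha-bromination proceeds through the enol, and a deficit of bromine followed by distillation holds back the 1,4-dibromide.

Step 8
Reactants: 7 5-(1,3-dioxolan-2-yl)-2-methyl-4H-pyran-4-thione; 9 1-bromobutane-2,3-dione
Product: 12 (Z)-1-[5-(1,3-dioxolan-2-yl)-2-methyl-4H-pyran-4-ylidene]butane-2,3-dione, via alkylsulfanylpyrylium bromide 10 (not isolated), via spiro-thiirane 11 (not isolated)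
Conditions: MeCN, 0 °C to rt; then PPh3, Et3N, rt
Reagents that add atoms: none
Why: In this Eschenmoser sulfide contraction the soft thione sulfur is alkylated by the alpha-bromo ketone, Et3N removes the acidic SCH2 proton of 10, the ylide closes on C4 of the pyrylium ring to thiirane 11 and PPh3 takes the sulfur, so the carbon reaches C4 only and never the open C-H position next to the ring oxygen; the push-pull alkene of 12 is configurationally mobile, so its E/Z composition is of no consequence (the Z form is drawn).

Step 9
Reactants: 12 (Z)-1-[5-(1,3-dioxolan-2-yl)-2-methyl-4H-pyran-4-ylidene]butane-2,3-dione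
Product: 13 (Z)-4-(2,3-dioxobutylidene)-6-methyl-4H-pyran-3-carbaldehyde (dione arm cis to the formyl-bearing ring carbon)
Conditions: 10% aq oxalic acid, THF, rt
Reagents that add atoms: water, O
Why: Acid-catalysed acetal hydrolysis should need only a weak acid here, because the oxocarbenium ion is stabilised through C8a=C1-O2 as a vinylogous dioxocarbenium ion, and such acid spares the dione and the pyranylidene unit.

Step 10
Reactants: 13 (Z)-4-(2,3-dioxobutylidene)-6-methyl-4H-pyran-3-carbaldehyde
Product: 14 (R)-7-hydroxy-3,7-dimethyl-6H-isochromene-6,8(7H)-dione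
Conditions: (5aR,10bS)-2-(pentafluorophenyl)-5a,10b-dihydro-4H,6H-indeno[2,1-b][1,2,4]triazolo[4,3-d][1,4]oxazin-2-ium tetrafluoroborate (15 mol %), i-Pr2NEt (15 mol %), toluene (0.02 M), rt, argon
Reagents that add atoms: none
Why: The free triazolylidene adds to the C8 formyl group and a proton shift gives the Breslow enaminol, whose C8 carbon attacks the C7 carbonyl, after which the adduct collapses, the carbene leaves and the C8 ketone and the C7 tertiary carbinol are in place. The closest known reaction type is the chiral-triazolium-catalysed intramolecular crossed aldehyde-ketone benzoin that gives six-membered tertiary alpha-ketols. The carbocycle C4a-C5-C6-C7-C8-C8a closes in the 6-exo-trig mode from the Z form of 13, which is replenished from the E form because the C4a=C5 bond of this push-pull (pyrylium enolate) system rotates easily. C7, the only stereocentre, is controlled by the aminoindanol backbone and the N-C6F5 group of the carbene, which leave one face of the enaminol open so that C8 meets the Si face of the C7 ketone and the R configuration results. The step needs C7 to react instead of C6 and acyl-anion instead of homoenolate reactivity: C6 is a doubly vinylogous ester carbonyl and would close a strained five-membered ring, C7 is an unconjugated ketone activated by its neighbour, and the homoenolate carbon C1 carries the donor oxygen O2 and has no electrophile within reach. A catalytic amount of weak base, the electron-poor carbene, dilution and exclusion of air should keep enolisation of the methyl ketone, carbene attack on the dione and oxidation of the enaminol in check.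

Step 11
Reactants: 15 linoleic acid ((9Z,12Z)-octadeca-9,12-dienoic acid)
Product: 16 linoleoyl chloride ((9Z,12Z)-octadeca-9,12-dienoyl chloride)
Conditions: (COCl)2, DMF (cat.), CH2Cl2, 0 °C to rt, argon
Reagents that add atoms: oxalyl chloride, O=C(Cl)C(=O)Cl
Why: Acid chloride formation through the Vilsmeier-type chloroiminium species runs under neutral, cold conditions that neither isomerise nor conjugate the skipped Z,Z-diene.

Step 12
Reactants: 14 (R)-7-hydroxy-3,7-dimethyl-6H-isochromene-6,8(7H)-dione; 16 linoleoyl chloride
Product: 17 (R)-3,7-dimethyl-6,8-dioxo-7,8-dihydro-6H-isochromen-7-yl (9Z,12Z)-octadeca-9,12-dienoate (target)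
Conditions: Et3N, DMAP (cat.), CH2Cl2, 0 °C to rt, argon, dark
Reagents that add atoms: none
Why: DMAP-catalysed acylation through the N-acylpyridinium ion overcomes the hindrance of the tertiary alcohol, and because only the O-H bond is broken at a carbon without alpha-hydrogen, the R configuration at C7 is retained.

## Compound list

1 | kojic acid, 5-hydroxy-2-(hydroxymethyl)-4H-pyran-4-one | O=C1C=C(CO)OC=C1O | starting material
2 | chlorokojic acid, 2-(chloromethyl)-5-hydroxy-4H-pyran-4-one | O=C1C=C(CCl)OC=C1O | intermediate
3 | allomaltol, 5-hydroxy-2-methyl-4H-pyran-4-one | CC1=CC(=O)C(O)=CO1 | intermediate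
4 | 6-methyl-4-oxo-4H-pyran-3-yl trifluoromethanesulfonate | CC1=CC(=O)C(OS(=O)(=O)C(F)(F)F)=CO1 | intermediate
5 | 6-methyl-4-oxo-4H-pyran-3-carbaldehyde | CC1=CC(=O)C(C=O)=CO1 | intermediate
6 | 5-(1,3-dioxolan-2-yl)-2-methyl-4H-pyran-4-one | CC1=CC(=O)C(C2OCCO2)=CO1 | intermediate
7 | 5-(1,3-dioxolan-2-yl)-2-methyl-4H-pyran-4-thione | CC1=CC(=S)C(C2OCCO2)=CO1 | intermediate
8 | butane-2,3-dione | CC(=O)C(C)=O | starting material
9 | 1-bromobutane-2,3-dione | CC(=O)C(=O)CBr | intermediate
10 | 4-[(2,3-dioxobutyl)sulfanyl]-5-(1,3-dioxolan-2-yl)-2-methylpyrylium bromide (not isolated) | CC(=O)C(=O)CSc1cc(C)[o+]cc1C2OCCO2.[Br-] | intermediate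
11 | spiro-thiirane, 1-[4-(1,3-dioxolan-2-yl)-7-methyl-6-oxa-1-thiaspiro[2.5]octa-4,7-dien-2-yl]propane-1,2-dione (racemic, transient, not isolated) | CC(=O)C(=O)C1SC12C=C(C)OC=C2C3OCCO3 | intermediate
12 | (Z)-1-[5-(1,3-dioxolan-2-yl)-2-methyl-4H-pyran-4-ylidene]butane-2,3-dione (E/Z mobile, Z drawn) | CC(=O)C(=O)/C=C1/C=C(C)OC=C1C2OCCO2 | intermediate
13 | (Z)-4-(2,3-dioxobutylidene)-6-methyl-4H-pyran-3-carbaldehyde (E/Z mobile, reactive Z form drawn) | CC(=O)C(=O)/C=C1/C=C(C)OC=C1C=O | intermediate
14 | (R)-7-hydroxy-3,7-dimethyl-6H-isochromene-6,8(7H)-dione | O[C@]1(C)C(=O)C=C2C=C(C)OC=C2C1=O | intermediate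
15 | linoleic acid, (9Z,12Z)-octadeca-9,12-dienoic acid | CCCCC/C=C\C/C=C\CCCCCCCC(=O)O | starting material
16 | linoleoyl chloride, (9Z,12Z)-octadeca-9,12-dienoyl chloride | CCCCC/C=C\C/C=C\CCCCCCCC(=O)Cl | intermediate
17 | (R)-3,7-dimethyl-6,8-dioxo-7,8-dihydro-6H-isochromen-7-yl (9Z,12Z)-octadeca-9,12-dienoate | CCCCC/C=C\C/C=C\CCCCCCCC(=O)O[C@]1(C)C(=O)C=C2C=C(C)OC=C2C1=O | target

## Step count

Total step count: 12.
Longest linear sequence: 10 (steps 1 to 6, 8, 9, 10 and 12).

## Steps most likely to fail

**1. Step 10.**
- Risk: the bulky chiral carbene may add only sluggishly to the deactivated, vinylogous-formate aldehyde. Face selection between the small methyl group and the flat C6 acyl group at C7 may be poor. Reversible addition may erode the enantiomeric purity further.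
- Fallback, from 13 back to 14: stereocontrol is moved from catalysis to resolution.
- The ring is closed with a small, more nucleophilic achiral carbene, made from 2-(pentafluorophenyl)-6,7-dihydro-5H-pyrrolo[2,1-c][1,2,4]triazol-2-ium tetrafluoroborate and i-Pr2NEt in toluene. This should give racemic 7-hydroxy-3,7-dimethyl-6H-isochromene-6,8(7H)-dione F1.
- The enantiomers are separated by preparative chromatography on a polysaccharide chiral stationary phase. The R enantiomer is 14, and (S)-7-hydroxy-3,7-dimethyl-6H-isochromene-6,8(7H)-dione F2 is set aside.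

**2. Step 8.**
- Risk: the sulfur ylide may close through the acyl oxygen to a 1,3-oxathiole instead of through carbon. Sulfur extrusion may stay incomplete. The free dione may self-condense under the amine base.
- Fallback, from 6 back to 13: C4a-C5 is made by 1,2-addition of a hard carbon nucleophile followed by a 1,3-oxygen shift.
- Commercial 4-(trimethylsilyl)but-3-yn-2-one is ketalised (Noyori ketalisation: TMSOCH2CH2OTMS, cat. TMSOTf, CH2Cl2, -78 °C) to 2-methyl-2-[(trimethylsilyl)ethynyl]-1,3-dioxolane F3.
- Desilylation (K2CO3, MeOH) gives 2-ethynyl-2-methyl-1,3-dioxolane F4.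
- Its cerium acetylide (n-BuLi, then CeCl3, THF, -78 °C) adds to the pyranone carbonyl of 6. The product should be racemic 5-(1,3-dioxolan-2-yl)-2-methyl-4-[(2-methyl-1,3-dioxolan-2-yl)ethynyl]-4H-pyran-4-ol F5.
- Aqueous acid (p-TsOH, THF/H2O, rt to 40 °C) then brings about the Meyer-Schuster rearrangement of the propargylic carbinol and the hydrolysis of both dioxolanes in one pot, which gives 13.

**3. Step 4.**
- Risk: hydride transfer from the silane to the organopalladium species before CO insertion would remove the triflate reductively instead of formylating the ring.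
- Fallback, from 4 back to 5: the carbon is brought in as an alkene and cut down afterwards.
- Suzuki-Miyaura vinylation (potassium vinyltrifluoroborate, PdCl2(dppf), Et3N, i-PrOH/H2O, 80 °C) should give 2-methyl-5-vinyl-4H-pyran-4-one F6.
- Lemieux-Johnson cleavage (OsO4 cat., NaIO4, 2,6-lutidine, dioxane/H2O) of the only electron-rich, unhindered alkene then gives 5.

## Further compounds

F1 | step 10 | racemic 7-hydroxy-3,7-dimethyl-6H-isochromene-6,8(7H)-dione | OC1(C)C(=O)C=C2C=C(C)OC=C2C1=O
F2 | step 10 | (S)-7-hydroxy-3,7-dimethyl-6H-isochromene-6,8(7H)-dione | O[C@@]1(C)C(=O)C=C2C=C(C)OC=C2C1=O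
F3 | step 8 | 2-methyl-2-[(trimethylsilyl)ethynyl]-1,3-dioxolane | C[Si](C)(C)C#CC1(C)OCCO1
F4 | step 8 | 2-ethynyl-2-methyl-1,3-dioxolane | C#CC1(C)OCCO1
F5 | step 8 | racemic 5-(1,3-dioxolan-2-yl)-2-methyl-4-[(2-methyl-1,3-dioxolan-2-yl)ethynyl]-4H-pyran-4-ol | CC1=CC(O)(C#CC2(C)OCCO2)C(C3OCCO3)=CO1
F6 | step 4 | 2-methyl-5-vinyl-4H-pyran-4-one | C=CC1=COC(C)=CC1=O
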